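I start from rates. The question concerns this flask, with the partner added in portions:

| flask | substrate | partner | initiator | remark | time |
|---|---|---|---|---|---|
| autumn | 0.11 M | 0.198 M (in portions, 3) | 2.6 mM | run made earlier; portions every 3.0 min |  |
| spring | 0.44 M | 0.198 M (in portions, 3) | 2.6 mM | run made earlier; portions every 3.0 min |  |
| noon | 0.22 M | 0.198 M (in portions, 3) | 3.9 mM | run made earlier; portions every 3.0 min |  |
| flask | 0.22 M | 0.198 M (in portions, 3) | 2.6 mM | the portions of partner follow each other after 3.0 min, the first at the start | 10 min |

- autumn (time / min: substrate / %, product / %): 1.00: 91, 9; 2.50: 86, 18; 3.00: 81, 19; 5.00: 70, 31; 6.00: 65, 36; 8.00: 55, 44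
- spring (time / min: substrate / %, product / %): 0.667: 96, 4; 1.00: 96, 7; 1.33: 95, 5; 2.50: 92, 7; 3.00: 91, 8; 5.00: 85, 16; 8.00: 77, 26
- noon (time / min: substrate / %, product / %): 0.667: 96, 7; 2.00: 85, 12; 4.00: 79, 24; 6.00: 70, 29; 8.00: 56, 43

(readings scatter by 1.5 percentage points)

- the numbers in the tables scatter with a standard deviation of 1.5 percentage points
- the reaction counts as stopped when no species that holds the substrate changes by six tenths of a point or more over the second half of the time

- which holds at 10 min: what has brought the reaction to rest, or that it has not come to rest (the partner has run out first / forward and back rates have come level / it is still moving / all of the substrate has reacted)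
- share of the substrate used up at 10 min
- product at 10 min, in percent of the substrate charged

In the autumn run, substrate and product add up to 99.0% at 8.00 min, so I count product as conversion. The mean rate up to that time is 6.05 mM min⁻¹ in autumn and 14.3 mM min⁻¹ in spring. I treat the reciprocal rate as two resistances in series, one fixed and one falling as the substrate charge rises. The line through both runs, which share their partner and initiator charges, has slope 14.0 min, which gives a top rate of 26.2 mM min⁻¹ and a half-speed charge, the substrate charge at which the mean rate at those charges is half the top rate, of 0.367 M.

For the flask, the rule gives 9.83 mM min⁻¹. The noon run, with 1.50 times the initiator, reads 11.8 mM min⁻¹, which is faster by a factor of 1.20; the square root of the initiator ratio is 1.22. Held for 10 min, the flask's rate gives 44.7%.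

Partner is the limiting reagent by charge, 0.198 M against 0.22 M, and the spring run reads 114 mM of product at 8.00 min from the same partner charge, more than the 98.3 mM my rate asks of the flask. The second half of the flask's time should add about 22 percentage points, so I call it still moving.

The weak link is the stretch beyond the last reading of the runs, at 8.00 min. In the noon run, the rate from 4.00 min to 8.00 min reads 0.884 of the mean rate up to 8.00 min. Applied to the flask's last stretch, this takes off 1 point, against a scatter of 1.5 points, and I commit to 43.6%.

The forecast says it is still moving, with 42% used up and 42% product. It holds that “the kinetics look saturating”, and my figure stands 1.6 points higher.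

At 10 min the flask has used 44.5% of its substrate and holds 44.5% product: it is still moving.

    substrate + initiating radical → capped initiator + first chain carrier (k = 3.90 × 10⁶ M⁻¹ s⁻¹)
    substrate + second chain carrier → by-product + first chain carrier (k = 22000 M⁻¹ s⁻¹)
    2 first chain carrier → ended chains A (k = 3.00 × 10⁶ M⁻¹ s⁻¹)
    partner → decomposed reagent (k = 0.240 min⁻¹)
    initiator → 2 initiating radical (k = 4.60 × 10⁻⁴ min⁻¹)
    partner + first chain carrier → product + second chain carrier (k = 92000 M⁻¹ s⁻¹)
    2 second chain carrier → ended chains B (k = 5.00 × 10⁶ M⁻¹ s⁻¹)

Over the second half of the time, the largest change in the flask is 20 points. Its mean rate over 10 min comes to 9.79 mM min⁻¹, against the 9.83 mM min⁻¹ from the rule, which rests on means over 8.00 min. For a neighbouring flask charged with 0.088 M of substrate, the same half-speed charge of 0.367 M gives an estimated 5.07 mM min⁻¹, and with the same late correction that is 56.3% conversion. That neighbouring flask stands at 55.1%.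

The readings are simulated with made-up constants; scatter was added.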